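(The runs are calculated on assumed constants; noise was put on by code.)

Starting material is the easy thing to watch, and in the dusk run it falls quickly and then stops, at 76.3% after 12.0 min and 76.7% after 20.0 min. We read this as reagent fading away, so we want its pseudo-first-order decay constant, which we call the reagent clock.

- dusk: starting material 0.64 M; reagent 0.832 M; second substrate 0.64 M; third substrate 1.3 M; run made earlier
- flask: starting material 0.64 M; reagent 0.832 M; second substrate 0.640 M; third substrate 0.640 M; time 1.0 h

dusk run (percent of the starting material charged)

| time / min | target / % | starting material / % |
|---|---|---|
| 2.50 | 8.8 | 84.1 |
| 6.00 | 6.4 | 78.3 |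
| 12.0 | 3.9 | 76.3 |
| 20.0 | 1.4 | 76.7 |

(scatter of a reading: 0.3 percentage points)

- when, up to 1.0 h, the flask holds most target, in min
- the amount of target, in percent of the starting material charged, at that time



We have two ways to the clock. The first compares the logarithmic falls of starting material in the first two intervals and never touches the stall:

clock = 0.407 min⁻¹

The second follows the remaining fall towards the stall:

clock = 0.379 min⁻¹

The second rests on a remaining fall of 2 percentage points against a scatter of 0.3 points, so the two do not really part, and we take their mean, 0.393 min⁻¹.

The dose is the logarithm of charged over stalled starting material, and in dusk it is 0.270. Dose times clock, scaled by charges, gives the part of the clock that we book to starting material, 0.0817 min⁻¹. We charge the rest, crudely, to the third substrate and scale it to the flask: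

flask clock = 0.235 min⁻¹
flask dose = dusk dose × dusk clock / flask clock = 0.452

So we expect the flask to stall near 63.6%. At its first reading, the highest target among the dusk readings, dusk showed 55.3% of the converted starting material as target, and we assume the same share at the same time in the flask, which gives our own peak, 10.1% near 2.50 min.

The forecast says 11.5% at 3 min, on the ground that “the reagent survives somewhat longer, so more starting material converts”, and its amount stands higher than ours.

The flask gives 10.2% at 2.73 min.

    starting material + reagent ⇌ target (K = 0.570 M⁻¹, k = 0.150 M⁻¹ min⁻¹)
    second substrate + reagent → second product (k = 0.0300 M⁻¹ min⁻¹)
    third substrate + reagent → third product (k = 0.160 M⁻¹ min⁻¹)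
    target ⇌ isomer of the product (K = 1.10, k = 0.240 min⁻¹)
    target → over-reaction product (k = 0.210 min⁻¹)

After 1.00 h the flask holds 62.2% of its starting material, against our stall of 63.6%, and 1.22% of its reagent. The neighbouring flask has the same charges except for 0.26 M of third substrate, so our reckoning gives it a clock of 0.144 min⁻¹ and a dose of 0.738, which puts its stall near 47.8%. That neighbour reaches 11.1% of target at best and holds 45.3% of its starting material after 1.00 h.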